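The central ring (C1 OMe, C3 OH, 4-hydroxybenzyl at C2, C4 and C6, arylethyl at C5) has its oxygens on alternate carbons, the imprint of a folded 1,3,5-tricarbonyl chain. Without the O-methyl it is symmetric about the C2–C5 axis. The plan cuts the C5–C6 bond. One telescoped operation unlocks a fully substituted 4-pyranone to the open chain, closes the ester-bearing carbon onto the arylethyl ketone, dehydrates, and expels the ester carbon as CO2 to aromatise. The precursor carries all four arms as benzyl ethers and a tert-butyl ester on the future C6. A methyl ester would be saponified and lost before the ring opens, which would erase the bias between the two chain ends.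

Key step: step 7

Remark on the chemistry: the target has no stereocentre. Compounds 7, 10, 12 and 13 are racemic and 11 is a mixture of diastereomers and tautomers; all these centres vanish on aromatisation. Hydroxide entering at C2 or at C6 of 10 leads to the same open chain 11.

Step 1
Reactants: 1 2,6-dimethyl-4H-pyran-4-one
Product: 2 3,5-dibromo-2,6-dimethyl-4H-pyran-4-one
Conditions: Br2 (2.3 equiv), NaOAc (2.5 equiv), AcOH, 60 °C
Reagents that add atoms: bromine, BrBr
Why: C3 and C5 are the electron-rich β-carbons of the ring enol ether units, so buffered electrophilic bromination (addition–elimination, a vinylogous ester α-halogenation) should take both remaining ring C–H positions and then stop.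

Step 2
Reactants: 3 4-benzyloxybenzyl chloride
Product: 4 (4-benzyloxybenzyl)zinc chloride, kept as a titrated THF solution
Conditions: Zn dust (1.5 equiv), LiCl (1.5 equiv), THF, 25 °C
Reagents that add atoms: zinc, [Zn]
Why: Direct zinc insertion into a benzylic chloride in the presence of LiCl is a standard organozinc preparation, and choosing the chloride over the more labile bromide limits Wurtz-type homocoupling of this electron-rich benzyl unit.

Step 3
Reactants: 2 3,5-dibromo-2,6-dimethyl-4H-pyran-4-one; 4 (4-benzyloxybenzyl)zinc chloride (2.6 equiv)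
Product: 5 3,5-bis(4-benzyloxybenzyl)-2,6-dimethyl-4H-pyran-4-one
Conditions: Pd(OAc)2 (2 mol %), SPhos (4 mol %), THF, 25 to 50 °C
Reagents that add atoms: none
Why: Twofold Negishi coupling: the α-bromoenone C–Br bonds add readily to zerovalent palladium carrying the bulky biarylphosphine, the benzylzinc reagent has no β-hydrogen to lose, and it is too mild to attack the pyranone carbonyl.

Step 4
Reactants: 5 3,5-bis(4-benzyloxybenzyl)-2,6-dimethyl-4H-pyran-4-one
Product: 6 tert-butyl 2-[3,5-bis(4-benzyloxybenzyl)-6-methyl-4-oxo-4H-pyran-2-yl]acetate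
Conditions: LiN(SiMe3)2 (2.2 equiv), THF, −78 °C; Boc2O (1.05 equiv), −78 to −20 °C; AcOH quench
Reagents that add atoms: di-tert-butyl dicarbonate, CC(C)(C)OC(=O)OC(=O)OC(C)(C)C
Why: Lateral (vinylogous) deprotonation of a 2-methyl-4-pyranone followed by Claisen-type C-acylation with Boc2O; the two methyl groups are equivalent, and the second equivalent of base stores the product as its stabilised enolate, which prevents a second acylation.

Step 5
Reactants: 6 tert-butyl 2-[3,5-bis(4-benzyloxybenzyl)-6-methyl-4-oxo-4H-pyran-2-yl]acetate; 3 4-benzyloxybenzyl chloride (1.0 equiv)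
Product: 7 racemic tert-butyl 2-[3,5-bis(4-benzyloxybenzyl)-6-methyl-4-oxo-4H-pyran-2-yl]-3-(4-benzyloxyphenyl)propanoate
Conditions: KOtBu (1.05 equiv), THF, 0 °C; 3, n-Bu4NI (10 mol %), 0 °C to rt
Reagents that add atoms: none
Why: SN2 alkylation of a doubly stabilised (ester plus vinylogous ketone) enolate, run with one equivalent of electrophile so that the hindered, less acidic product is not alkylated again; the new stereocentre forms as a racemate and is erased in step 7.

Step 6
Reactants: 7 racemic tert-butyl 2-[3,5-bis(4-benzyloxybenzyl)-6-methyl-4-oxo-4H-pyran-2-yl]-3-(4-benzyloxyphenyl)propanoate; 8 3-benzyloxybenzyl bromide (1.0 equiv)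
Product: 10 racemic tert-butyl 2-{3,5-bis(4-benzyloxybenzyl)-6-[2-(3-benzyloxyphenyl)ethyl]-4-oxo-4H-pyran-2-yl}-3-(4-benzyloxyphenyl)propanoate, via dilithio dianion 9 (not isolated)
Conditions: LiN(iPr)2 (2.2 equiv), THF, −78 to −40 °C; 8, −78 to −30 °C; AcOH quench
Reagents that add atoms: none
Why: Two equivalents of amide base remove the ester α-proton and one proton of the C6 methyl group, and, as in the γ-alkylation of β-keto ester dianions, the last-formed and least stabilised carbanion of 9 takes the benzylic bromide while the hindered tertiary ester enolate stays a spectator and is reprotonated to the racemate on quench.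

Step 7
Reactants: 10 racemic tert-butyl 2-{3,5-bis(4-benzyloxybenzyl)-6-[2-(3-benzyloxyphenyl)ethyl]-4-oxo-4H-pyran-2-yl}-3-(4-benzyloxyphenyl)propanoate
Product: 14 2,4,6-tris(4-benzyloxybenzyl)-5-[2-(3-benzyloxyphenyl)ethyl]benzene-1,3-diol, via open-chain triketo ester 11 (not isolated), via blocked dienone ester 12 (not isolated), via dienone carboxylic acid 13 (not isolated)
Conditions: KOH (10 equiv), 1,4-dioxane–H2O 4:1, degassed, Ar, 85 °C; 1 M HCl to pH 3 at 0 °C, extraction into CH2Cl2; then TFA–CH2Cl2 1:4, 0 °C to rt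
Reagents that add atoms: water (delivered as hydroxide), O
Why: Conjugate addition of hydroxide at C6 (or C2) of the pyranone gives a hemiketal enolate whose ring C–O bond breaks, which releases the 1,3,5-triketone as the enolate of 11. The carbon of 11 that lies between ester and ketone then adds to the remote arylethyl ketone in a geometrically favoured 6-exo-trig aldol closure that makes the C5–C6 bond and the only new ring, and E1cB loss of water gives dienone 12, which rests in base as a vinylogous carboxylate. The closest known reaction type is the base-induced conversion of 4-pyranones, open triketones and 3,5,7-triketo esters into resorcinols and resorcylates. Because C6 of 12 is quaternary, aromatisation waits for the second stage, in which acid removes isobutene and β-keto acid 13 loses CO2 through its cyclic transition state to give the phenol directly; no stereocentre survives, so none needs control. The selectivity needed is between the two chain ends: the CH2 beside the arylethyl ketone could also attack the ketone next to the ester, but it is roughly six to seven pKa units less acidic than the keto ester carbon and its target carbonyl is tied up by enolisation from both sides, so under equilibrating hydroxide the ester-bearing end should react first. The tert-butyl ester secures this bias because it resists saponification (no early decarboxylation) and is too poor an electrophile for the competing Claisen closure, and the benzyl ethers keep the para-oxygenated arms from leaving as quinone methides.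

Step 8
Reactants: 14 2,4,6-tris(4-benzyloxybenzyl)-5-[2-(3-benzyloxyphenyl)ethyl]benzene-1,3-diol
Product: 15 2,4,6-tris(4-benzyloxybenzyl)-5-[2-(3-benzyloxyphenyl)ethyl]-3-methoxyphenol
Conditions: Me2SO4 (1.0 equiv), K2CO3 (1.1 equiv), acetone, 40 °C; recovered 14 recycled
Reagents that add atoms: dimethyl sulfate, COS(=O)(=O)OC
Why: Williamson-type O-methylation with a hard electrophile, which favours oxygen over ring carbon; the C2–C5 axis makes both hydroxyls equivalent so only one monoether can form, and a limiting charge of reagent with recycling of recovered 14 keeps the diether down.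

Step 9
Reactants: 15 2,4,6-tris(4-benzyloxybenzyl)-5-[2-(3-benzyloxyphenyl)ethyl]-3-methoxyphenol
Product: 16 2,4,6-tris(4-hydroxybenzyl)-5-[2-(3-hydroxyphenyl)ethyl]-3-methoxyphenol (CNP0262401.0)
Conditions: H2 (1 atm), 10% Pd/C, EtOAc–MeOH, rt
Reagents that add atoms: none
Why: Catalytic hydrogenolysis of the four aryl benzyl ethers over palladium; the diarylmethane and bibenzyl C–C bonds, the methyl ether and the arenes are inert under these conditions.

Compound list
1 | 2,6-dimethyl-4H-pyran-4-one | Cc1cc(=O)cc(C)o1 | starting material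
2 | 3,5-dibromo-2,6-dimethyl-4H-pyran-4-one | Cc1oc(C)c(Br)c(=O)c1Br | intermediate
3 | 4-benzyloxybenzyl chloride | ClCc1ccc(OCc2ccccc2)cc1 | starting material
4 | (4-benzyloxybenzyl)zinc chloride | Cl[Zn]Cc1ccc(OCc2ccccc2)cc1 | intermediate
5 | 3,5-bis(4-benzyloxybenzyl)-2,6-dimethyl-4H-pyran-4-one | Cc1oc(C)c(Cc2ccc(OCc3ccccc3)cc2)c(=O)c1Cc1ccc(OCc2ccccc2)cc1 | intermediate
6 | tert-butyl 2-[3,5-bis(4-benzyloxybenzyl)-6-methyl-4-oxo-4H-pyran-2-yl]acetate | CC(C)(C)OC(=O)Cc1oc(C)c(Cc2ccc(OCc3ccccc3)cc2)c(=O)c1Cc1ccc(OCc2ccccc2)cc1 | intermediate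
7 | racemic tert-butyl 2-[3,5-bis(4-benzyloxybenzyl)-6-methyl-4-oxo-4H-pyran-2-yl]-3-(4-benzyloxyphenyl)propanoate | CC(C)(C)OC(=O)C(Cc1ccc(OCc2ccccc2)cc1)c1oc(C)c(Cc2ccc(OCc3ccccc3)cc2)c(=O)c1Cc1ccc(OCc2ccccc2)cc1 | intermediate
8 | 3-benzyloxybenzyl bromide | BrCc1cccc(OCc2ccccc2)c1 | starting material
9 | dilithio dianion of 7 (ester α-carbon and C6 methyl carbon deprotonated) | [Li+].[Li+].[CH2-]c1oc([C-](Cc2ccc(OCc3ccccc3)cc2)C(=O)OC(C)(C)C)c(Cc2ccc(OCc3ccccc3)cc2)c(=O)c1Cc1ccc(OCc2ccccc2)cc1 | intermediate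
10 | racemic tert-butyl 2-{3,5-bis(4-benzyloxybenzyl)-6-[2-(3-benzyloxyphenyl)ethyl]-4-oxo-4H-pyran-2-yl}-3-(4-benzyloxyphenyl)propanoate | CC(C)(C)OC(=O)C(Cc1ccc(OCc2ccccc2)cc1)c1oc(CCc2cccc(OCc3ccccc3)c2)c(Cc2ccc(OCc3ccccc3)cc2)c(=O)c1Cc1ccc(OCc2ccccc2)cc1 | intermediate
11 | tert-butyl 2,4,6-tris(4-benzyloxybenzyl)-9-(3-benzyloxyphenyl)-3,5,7-trioxononanoate (stereoisomer and tautomer mixture) | CC(C)(C)OC(=O)C(Cc1ccc(OCc2ccccc2)cc1)C(=O)C(Cc1ccc(OCc2ccccc2)cc1)C(=O)C(Cc1ccc(OCc2ccccc2)cc1)C(=O)CCc1cccc(OCc2ccccc2)c1 | intermediate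
12 | racemic tert-butyl 1,3,5-tris(4-benzyloxybenzyl)-6-[2-(3-benzyloxyphenyl)ethyl]-4-hydroxy-2-oxocyclohexa-3,5-diene-1-carboxylate | CC(C)(C)OC(=O)C1(Cc2ccc(OCc3ccccc3)cc2)C(=O)C(Cc2ccc(OCc3ccccc3)cc2)=C(O)C(Cc2ccc(OCc3ccccc3)cc2)=C1CCc1cccc(OCc2ccccc2)c1 | intermediate
13 | racemic 1,3,5-tris(4-benzyloxybenzyl)-6-[2-(3-benzyloxyphenyl)ethyl]-4-hydroxy-2-oxocyclohexa-3,5-diene-1-carboxylic acid | OC(=O)C1(Cc2ccc(OCc3ccccc3)cc2)C(=O)C(Cc2ccc(OCc3ccccc3)cc2)=C(O)C(Cc2ccc(OCc3ccccc3)cc2)=C1CCc1cccc(OCc2ccccc2)c1 | intermediate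
14 | 2,4,6-tris(4-benzyloxybenzyl)-5-[2-(3-benzyloxyphenyl)ethyl]benzene-1,3-diol | Oc1c(Cc2ccc(OCc3ccccc3)cc2)c(O)c(Cc2ccc(OCc3ccccc3)cc2)c(CCc2cccc(OCc3ccccc3)c2)c1Cc1ccc(OCc2ccccc2)cc1 | intermediate
15 | 2,4,6-tris(4-benzyloxybenzyl)-5-[2-(3-benzyloxyphenyl)ethyl]-3-methoxyphenol | COc1c(Cc2ccc(OCc3ccccc3)cc2)c(O)c(Cc2ccc(OCc3ccccc3)cc2)c(CCc2cccc(OCc3ccccc3)c2)c1Cc1ccc(OCc2ccccc2)cc1 | intermediate
16 | 2,4,6-tris(4-hydroxybenzyl)-5-[2-(3-hydroxyphenyl)ethyl]-3-methoxyphenol (CNP0262401.0) | COc1c(Cc2ccc(O)cc2)c(O)c(Cc2ccc(O)cc2)c(CCc2cccc(O)c2)c1Cc1ccc(O)cc1 | target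

Total step count: 9. Longest linear sequence: 8 steps (1 → 2 → 5 → 6 → 7 → 10 → 14 → 15 → 16). Step 2 is a one-step side branch.

Steps most likely to fail

Step 7. Four things may go wrong:
- Hydroxide may cut the opened chain by retro-Claisen cleavage faster than the fully substituted carbanion adds to the flanked ketone.
- Deprotonation next to the ester may slow ring opening.
- Closure may start from the other chain end.
- The acid stage may detach or shift the 4-benzyloxybenzyl group on the quaternary ring carbon before the ester has gone.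

The fallback sets out from 6 and comes back at 14. It postpones the third benzyl group, so that the nucleophile is a secondary carbon and the ring aromatises at once without a blocked dienone. Compound 6 is doubly deprotonated with LiN(iPr)2 and alkylated with 8 at the methyl group to give tert-butyl 2-{3,5-bis(4-benzyloxybenzyl)-6-[2-(3-benzyloxyphenyl)ethyl]-4-oxo-4H-pyran-2-yl}acetate F1. KOH in aqueous dioxane converts this by the same C5–C6 aldol closure into tert-butyl 3,5-bis(4-benzyloxybenzyl)-6-[2-(3-benzyloxyphenyl)ethyl]-2,4-dihydroxybenzoate F2. TFA in CH2Cl2 frees 3,5-bis(4-benzyloxybenzyl)-6-[2-(3-benzyloxyphenyl)ethyl]-2,4-dihydroxybenzoic acid F3, and this crowded, electron-rich resorcylic acid should lose CO2 on gentle warming to give 2,4-bis(4-benzyloxybenzyl)-5-[2-(3-benzyloxyphenyl)ethyl]benzene-1,3-diol F4. Friedel–Crafts benzylation of F4 with 3 in hexafluoroisopropanol at rt can only strike the single free ring carbon, which is ortho and para to the hydroxyls, and gives 14.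

Step 6. The second deprotonation may stay incomplete. Proton shuffling between the anions may then divert the bromide to the ester carbon or cause double alkylation of the arm.

The fallback sets out from 7 and comes back at 10. It replaces kinetic dianion alkylation by a thermodynamically driven condensation and a reduction. Compound 7 and commercial 3-benzyloxybenzaldehyde are condensed with NaOEt in EtOH at rt. This is the usual styryl formation of 2-methyl-4-pyranones, in which only the methyl group can dehydrate after addition. The product is tert-butyl 2-{3,5-bis(4-benzyloxybenzyl)-6-[(E)-2-(3-benzyloxyphenyl)ethenyl]-4-oxo-4H-pyran-2-yl}-3-(4-benzyloxyphenyl)propanoate F5. Diimide (p-toluenesulfonyl hydrazide, NaOAc, aqueous DME, reflux) then saturates the disubstituted alkene without touching the benzyl ethers or the tetrasubstituted ring double bonds, and gives 10.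

Step 8. The two hydroxyls are equivalent, so over-methylation and incomplete conversion compete with monoether formation. The crowded resorcinolate may also be methylated on carbon with loss of aromaticity.

The fallback sets out from 10 and comes back at 15. It methylates before aromatisation, when only one acidic oxygen exists. Step 7 is stopped after the base stage and 12 is isolated. Me2SO4 and K2CO3 in acetone O-methylate its vinylogous acid to give tert-butyl 1,3,5-tris(4-benzyloxybenzyl)-6-[2-(3-benzyloxyphenyl)ethyl]-4-methoxy-2-oxocyclohexa-3,5-diene-1-carboxylate F6. This may be accompanied by the cross-conjugated isomer tert-butyl 1,3,5-tris(4-benzyloxybenzyl)-6-[2-(3-benzyloxyphenyl)ethyl]-2-methoxy-4-oxocyclohexa-2,5-diene-1-carboxylate F7. TFA in CH2Cl2 then removes isobutene and CO2 from either isomer, and because C1 and C3 of the arene are equivalent both converge on 15.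

Further compounds
F1 | step 7 | tert-butyl 2-{3,5-bis(4-benzyloxybenzyl)-6-[2-(3-benzyloxyphenyl)ethyl]-4-oxo-4H-pyran-2-yl}acetate | CC(C)(C)OC(=O)Cc1oc(CCc2cccc(OCc3ccccc3)c2)c(Cc2ccc(OCc3ccccc3)cc2)c(=O)c1Cc1ccc(OCc2ccccc2)cc1
F2 | step 7 | tert-butyl 3,5-bis(4-benzyloxybenzyl)-6-[2-(3-benzyloxyphenyl)ethyl]-2,4-dihydroxybenzoate | CC(C)(C)OC(=O)c1c(O)c(Cc2ccc(OCc3ccccc3)cc2)c(O)c(Cc2ccc(OCc3ccccc3)cc2)c1CCc1cccc(OCc2ccccc2)c1
F3 | step 7 | 3,5-bis(4-benzyloxybenzyl)-6-[2-(3-benzyloxyphenyl)ethyl]-2,4-dihydroxybenzoic acid | OC(=O)c1c(O)c(Cc2ccc(OCc3ccccc3)cc2)c(O)c(Cc2ccc(OCc3ccccc3)cc2)c1CCc1cccc(OCc2ccccc2)c1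
F4 | step 7 | 2,4-bis(4-benzyloxybenzyl)-5-[2-(3-benzyloxyphenyl)ethyl]benzene-1,3-diol | Oc1cc(CCc2cccc(OCc3ccccc3)c2)c(Cc2ccc(OCc3ccccc3)cc2)c(O)c1Cc1ccc(OCc2ccccc2)cc1
F5 | step 6 | tert-butyl 2-{3,5-bis(4-benzyloxybenzyl)-6-[(E)-2-(3-benzyloxyphenyl)ethenyl]-4-oxo-4H-pyran-2-yl}-3-(4-benzyloxyphenyl)propanoate | CC(C)(C)OC(=O)C(Cc1ccc(OCc2ccccc2)cc1)c1oc(/C=C/c2cccc(OCc3ccccc3)c2)c(Cc2ccc(OCc3ccccc3)cc2)c(=O)c1Cc1ccc(OCc2ccccc2)cc1
F6 | step 8 | tert-butyl 1,3,5-tris(4-benzyloxybenzyl)-6-[2-(3-benzyloxyphenyl)ethyl]-4-methoxy-2-oxocyclohexa-3,5-diene-1-carboxylate | CC(C)(C)OC(=O)C1(Cc2ccc(OCc3ccccc3)cc2)C(=O)C(Cc2ccc(OCc3ccccc3)cc2)=C(OC)C(Cc2ccc(OCc3ccccc3)cc2)=C1CCc1cccc(OCc2ccccc2)c1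
F7 | step 8 | tert-butyl 1,3,5-tris(4-benzyloxybenzyl)-6-[2-(3-benzyloxyphenyl)ethyl]-2-methoxy-4-oxocyclohexa-2,5-diene-1-carboxylate | CC(C)(C)OC(=O)C1(Cc2ccc(OCc3ccccc3)cc2)C(OC)=C(Cc2ccc(OCc3ccccc3)cc2)C(=O)C(Cc2ccc(OCc3ccccc3)cc2)=C1CCc1cccc(OCc2ccccc2)c1
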